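The data are calculated for an exercise; noise was put on by code.

Take each earlier run at its flat stretch and ask it one question: at what level of partner would substrate split evenly between target and its losses?

| setting | alpha | zeta | eta | gamma | summer | autumn | spring | dusk | winter |
|---|---|---|---|---|---|---|---|---|---|
| substrate | 2 mM | 2 mM | 2 mM | 1 mM | 2.0 mM (fed, over 80 s) | 2.0 mM (in portions, 3, over 80 s) | 2.0 mM | 2.0 mM | 2.0 mM |
| partner | 3 mM | 2 mM | 4.5 mM | 3 mM | 3.00 mM | 3.00 mM | 3.00 mM | 3.00 mM | 3.00 mM (fed, over 80 s) |
| protic impurity | 2 mM | 2 mM | 2 mM | 2 mM | 2.00 mM | 2.00 mM | 2.00 mM | 2.00 mM | 2.00 mM |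
| temperature | −25 °C | −14 °C | −25 °C | −14 °C | −20 °C | −20 °C | −20 °C |  |  |
| remark | run made earlier | run made earlier | run made earlier | run made earlier | all else is in the flask from the start; the feed brings no volume worth counting | first portion at the start, last at 80 s | everything together at the start | everything together at the start at −40 °C, warmed to −20 °C at 80 s | the addition at −40 °C, then warmed to −20 °C; the feed brings no volume worth counting |
| time |  |  |  |  | 2.0 min | 2.0 min | 2.0 min | 2.0 min | 2.0 min |

| run | time / s | target / % |
|---|---|---|
| alpha | 10.0 | 39.3 |
| alpha | 20.0 | 39.9 |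
| alpha | 30.0 | 39.6 |
| alpha | 50.0 | 40.1 |
| alpha | 80.0 | 40.1 |
| alpha | 90.0 | 40.8 |
| alpha | 120 | 39.5 |
| zeta | 10.0 | 28.2 |
| zeta | 20.0 | 28.8 |
| zeta | 30.0 | 28.4 |
| zeta | 50.0 | 29.2 |
| zeta | 80.0 | 28.6 |
| zeta | 90.0 | 29.1 |
| zeta | 120 | 29.7 |
| eta | 15.0 | 50.0 |
| eta | 30.0 | 50.4 |
| eta | 50.0 | 49.4 |
| eta | 60.0 | 50.4 |
| eta | 80.0 | 50.2 |
| eta | 90.0 | 48.8 |
| eta | 120 | 50.4 |
| gamma | 25.0 | 47.7 |
| gamma | 50.0 | 48.0 |
| gamma | 80.0 | 47.3 |
| gamma | 90.0 | 47.9 |
| gamma | 120 | 48.0 |

(readings scatter by 0.5 percentage points)

- in percentages every species weighs as the substrate in it: one side product B or side product C counts as two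
- for target the crystals are counted in
- as a solid, counted per litre of solution: crystals
- the numbers in the tables scatter with a standard deviation of 0.5 percentage points
- what may be going on: substrate + partner -> target; substrate -> side product A; 2 substrate -> side product B; crystals <-> target; partner + protic impurity -> quenched reagent; substrate + target -> side product C

- which flask leads in amount of target, in percent of the substrate charged ("all alike" within 1.5 percentage points) (summer / autumn / spring / dusk / winter / all alike)
- how much target is there at the end, in percent of the substrate charged: summer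
- how much target is there at the end, in percent of the substrate charged: autumn
- how much target is there at the end, in percent of the substrate charged: spring
- how much target is there at the end, in percent of the substrate charged: dusk
- how much target is there at the end, in percent of the substrate charged: winter

At a given partner level the coupling is pseudo-first-order in substrate, so I write the share going to target as mean partner over mean partner plus a loss level, the even-split concentration just named. I replace the falling partner by the mean of its start and end, counting what target takes and no quenching; in alpha, target already reads flat at 10.0 s.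

I read the runs row by row. Alpha gives 39.9 % of target at a mean partner of 2.60 mM, so its loss level is 3.92 mM. Eta, with more partner, gives 49.9 % but a loss level of 4.01 mM, so between these two runs the yield rises while the loss level shifts by 0.0900 mM. Zeta, warmer, gives 28.9 % and 4.22 mM. Gamma, at the same temperature with 1 mM of substrate against zeta's 2 mM and with more partner, gives 47.8 % and 3.02 mM. Alpha and eta lead me to assume that the drop from zeta to gamma comes from substrate, and extending that straight line down to no substrate leaves 1.82 mM, my estimate at −14 °C of the loss floor, the loss level with substrate very dilute.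

Spring has alpha's charges at −20 °C, so with a loss level midway between alpha's and zeta's, 4.07 mM, I reckon 39.0 %. Dusk starts colder, and alpha's loss level is lower than zeta's, so I expect a little more there.

I expect summer, being fed, to run near the floor, which I carry over unchanged to −20 °C, but protic impurity may take partner during the feed, and with spring's yield I reckon partner ending near 0.220 mM. A straight-line mean of 1.61 mM gives 47.0 %. Quenching finished at once gives a mean of 0.610 mM and 25.1 %. I have no reading of that speed, so I commit to the middle for summer, 36.1 %, which is less than my reckoning for spring, and I name dusk as leader.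

The forecast names summer, with 56 % there, 50 % in autumn, 38.5 % in spring, 44 % in dusk and 13 % in winter, holding that “Feeding substrate keeps it dilute and suppresses dimer”.

The flasks give 35.3 % in summer, 31.4 % in autumn, 39.0 % in spring, 42.2 % in dusk and 2.50 % in winter, so dusk leads.

    substrate + partner → target (k = 1090 M⁻¹ s⁻¹, Ea = 37.0 kJ mol⁻¹)
    substrate → side product A (k = 1.43 s⁻¹, Ea = 51.0 kJ mol⁻¹)
    2 substrate → side product B (k = 1770 M⁻¹ s⁻¹, Ea = 36.0 kJ mol⁻¹)
    crystals ⇌ target, rate k4*(cs4 - [target]) while solid is left; crystals form when [target] > cs4 (solubility = 1.60 mM, k = 0.645 s⁻¹)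
    partner + protic impurity → quenched reagent (k = 58.0 M⁻¹ s⁻¹, Ea = 38.0 kJ mol⁻¹)
    substrate + target → side product C (k = 11.1 M⁻¹ s⁻¹, Ea = 47.0 kJ mol⁻¹)
    (constants at −20 °C)

In spring the half-life of partner by quenching, as charged, is 5.98 s, far shorter than the feed of 80 s in summer, which starts with the same partner, protic impurity and temperature. Summer's 35.3 % on the floor of 1.82 mM reckons to a mean partner of 0.993 mM. Autumn's 31.4 % on the same floor reckons to 0.833 mM, but autumn holds more side product B than summer's 1.74 %, namely 28.6 %.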